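(The earlier runs and the new flask stem from a simulated flask from invented constants; the scatter is artificial.)

- Freeze the intermediate first. In the noon run it stays between 1% and 2% while product climbs to 28%, so we set its making equal to its use (the steady-state approximation). Then [intermediate] is the product rate divided by how often one intermediate is captured.

the same everywhere: starting material 26 mM
- noon: reagent 0.42 equiv; run made earlier
- winter: reagent 0.84 equiv; run made earlier
- dusk: reagent 2.4 equiv; run made earlier
- north: reagent 0.400 equiv; time 12 min
- south-east: reagent 0.500 equiv; time 12 min
- south: reagent 0.800 equiv; time 12 min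
- south-west: reagent 1.20 equiv; time 12 min
- north-east: reagent 2.00 equiv; time 12 min

| run | time / min | intermediate / % | product / % | starting material / % |
|---|---|---|---|---|
| noon | 1.00 | 1 | 6 | 94 |
| noon | 2.00 | 1 | 9 | 90 |
| noon | 5.00 | 2 | 14 | 83 |
| noon | 12.0 | 1 | 28 | 72 |
| winter | 1.00 | 0 | 5 | 94 |
| winter | 2.00 | 0 | 11 | 87 |
| winter | 5.00 | 1 | 23 | 78 |
| winter | 12.0 | 1 | 42 | 52 |
| dusk | 1.00 | 1 | 7 | 91 |
| dusk | 2.00 | 0 | 16 | 81 |
| dusk | 5.00 | 0 | 36 | 59 |
| dusk | 12.0 | 0 | 64 | 33 |

(readings scatter by 1.5 percentage points)

- "hardly changes" means that all values lie within two and a half points (for a concentration: within two and a half percent of the largest)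

- [intermediate] at the end for north, south-east, south, south-west, north-east, in this order
- the shape of the row from first to last (falls, then rises / hardly changes / rises all the way / rises, then falls / falls all the way)

- Take the rate in the noon run. Product forms at 1.17 mM min⁻¹ over the first 2.00 min, but at 0.520 mM min⁻¹ from 5.00 min to 12.0 min, a fall by a factor of 0.444.
- If one reagent goes into each product, reagent between those windows falls by a factor of 0.560 and starting material by 0.816. Together these give 0.457, close to the fall we read.
- Our carried quantity is the capture frequency, the late product rate over the mean [intermediate] of the noon readings, 0.325 mM: 1.60 min⁻¹ in the noon run's late window, taken as proportional to reagent left. It is a rough reading: those intermediate readings of 1% to 2% stand against a scatter of 1.5 percentage points.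
- In our reckoning at noon's charge, reagent enters the product rate and the capture frequency alike and cancels, so we scale [intermediate] with starting material from the late window to the end. Our estimate for north, charged much like noon, is 0.302 mM.
- For north-east we borrow the dusk run's late rate, 1.04 mM min⁻¹, slowed to 0.746 mM min⁻¹ at the end. Our estimate of capture in north-east is 10.4 min⁻¹, which gives 0.0720 mM, so our estimate for north stands above the one for north-east and we expect the row to fall.
- The forecast gives 0.3 mM, 0.26 mM, 0.19 mM, 0.14 mM and 0.09 mM, shape falls all the way, on the ground that “More reagent leaves less starting material and seems to lower the ratio too”. Its north-east point lies above our 0.0720 mM.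
- The flask gives 0.276 mM, 0.246 mM, 0.178 mM, 0.122 mM and 0.0687 mM, shape falls all the way.

    starting material ⇌ intermediate + leaving ligand (K = 1.70 × 10⁻⁵ M, k = 0.156 min⁻¹)
    reagent + intermediate → product (k = 312 M⁻¹ min⁻¹)
    crystals ⇌ leaving ligand, rate k3*(cs3 - [leaving ligand]) while solid is left; crystals form when [leaving ligand] > cs3 (solubility = 1.00 mM, k = 6.97 min⁻¹)

- In north, capture by reagent alone, at charged concentrations, has a half-life of 0.21 min, short against 12 min. In south, 47% of the reagent charge is left at 12.0 min, which puts the capture frequency at 2.84 min⁻¹. With 0.178 mM of intermediate in south, that reckons to a product rate of 0.506 mM min⁻¹ at that moment, while south's product gain from 6.00 min to 12.0 min averages 0.687 mM min⁻¹.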